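The constants of this chemistry are not given, so we need one that can be read from the runs. Suppose that a working form of the catalyst, at each moment, either meets substrate and turns over or meets capture agent and is lost. The two rates then stand as a selectivity factor times substrate over capture agent. That comparison drifts against turnover as substrate falls, and summing the turns until the catalyst is gone, with capture agent taken as staying at its charge, gives: ln(substrate charged / substrate left) = factor × catalyst charged / capture agent charged, both in mM.

| flask | substrate | partner | capture agent | free catalyst | remark | time |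
|---|---|---|---|---|---|---|
| amber | 21 mM | 0.42 equiv | 21 mM | 2 mol% | run made earlier |  |
| ochre | 21 mM | 0.92 equiv | 21 mM | 2 mol% | run made earlier |  |
| green | 21 mM | 1.2 equiv | 21 mM | 1.5 mol% | run made earlier |  |
| Tuesday's | 10 mM | 1.20 equiv | 5.00 mM | 2 mol% |  | 12 h |
| Sunday's | 21 mM | 1.20 equiv | 21.0 mM | 2 mol% |  | 12 h |
| Thursday's | 21 mM | 1.20 equiv | 21.0 mM | 0.5 mol% |  | 12 h |
| Friday's | 80 mM | 0.800 equiv | 10.0 mM | 2 mol% |  | 12 h |
| Saturday's | 21 mM | 1.20 equiv | 5.00 mM | 8 mol% |  | 12 h |
| Monday's | 8.0 mM | 1.20 equiv | 21.0 mM | 2 mol% |  | 12 h |

| run | time / h | product / % | substrate / % |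
|---|---|---|---|
| amber | 1.50 | 14.6 | 84.9 |
| amber | 3.00 | 24.7 | 75.0 |
| amber | 5.00 | 31.7 | 67.3 |
| amber | 6.00 | 33.4 | 65.2 |
| amber | 8.00 | 37.6 | 61.9 |
| amber | 10.0 | 38.7 | 61.7 |
| amber | 12.0 | 40.4 | 60.0 |
| ochre | 1.00 | 17.1 | 81.5 |
| ochre | 1.33 | 21.8 | 77.5 |
| ochre | 2.00 | 32.4 | 68.9 |
| ochre | 3.00 | 40.9 | 58.3 |
| ochre | 5.00 | 54.1 | 45.4 |
| ochre | 8.00 | 64.4 | 35.9 |
| ochre | 12.0 | 70.7 | 29.1 |
| green | 1.00 | 15.9 | 83.0 |
| green | 3.00 | 36.5 | 61.1 |
| green | 6.00 | 53.6 | 46.2 |
| green | 8.00 | 58.0 | 40.9 |
| green | 12.0 | 63.4 | 35.9 |

(readings scatter by 0.5 percentage points)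

- the numbers in the tables scatter with a standard deviation of 0.5 percentage points
- a reading or a percentage of product counts all its forms, free or not
- no earlier run changes the charge of capture agent; that part of a forecast is a guess

- the flasks put in order of amount of product, in percent of the substrate charged, best first, at 12 h (Tuesday's / Sunday's / Thursday's / Friday's / Saturday's / Monday's)
- the same order at 40 min (Tuesday's / Sunday's / Thursday's / Friday's / Saturday's / Monday's)
- the amount of product, in percent of the substrate charged of the flask you put first, at 12 h
- the amount of product, in percent of the substrate charged of the flask you put last, at 12 h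

Which numbers must be good? Partner enters as a cap, the limiting reagent: amber reads 40.4 % of product at its last reading with 0.42 equiv charged, so we cap Friday's at its 0.800 equiv. The scatter of 0.5 percentage points is less than the 5 points by which green's substrate still fell between its last two readings. Taking the earlier reading instead would move Sunday's reckoned substrate by 4.8 points, so the reckoning hangs on whether green had finished. The capture charge stands in the denominator, and no earlier run varies it, so that dependence is our guess.

Green's last reading, 35.9 % of substrate at 1.5 mol% of catalyst, taken as the end of green's catalyst, gives as a reading the selectivity factor 68.3. Our own reckoning of the substrate turned over once the catalyst is spent, which we take as product, is then Saturday's >99.9 %, Tuesday's 93.5 %, Friday's at its partner cap, Sunday's 74.5 %, Monday's 40.6 % and Thursday's 28.9 %. We commit to that order, with Tuesday's least sure: the reckoning counts turns to the end of the catalyst and does not tell whether Tuesday's gets there by 12 h.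

The forecast differs: Sunday's > Saturday's > Friday's > Tuesday's > Thursday's > Monday's at 12 h and Saturday's > Friday's > Sunday's > Tuesday's > Thursday's > Monday's at 40 min, with 73 % for the first flask and 39 % for the last, Saturday's and Friday's being expected to “stall once their capture agent is used up”.

The flasks give Saturday's > Tuesday's > Friday's > Sunday's > Monday's > Thursday's at 12 h and Saturday's > Friday's > Sunday's > Tuesday's > Monday's > Thursday's at 40 min, from 100 % down to 27.0 %, and Saturday's ends with 66.4 % of its capture agent left.

    catalyst intermediate A + capture agent → trapped intermediate (k = 3.54 L mol⁻¹ min⁻¹)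
    catalyst intermediate B ⇌ free catalyst + product (K = 0.00760 M, k = 0.419 min⁻¹)
    partner + free catalyst → catalyst intermediate A (k = 18.5 L mol⁻¹ min⁻¹)
    crystals ⇌ product, rate k4*(cs4 - [product]) while solid is left; crystals form when [product] > cs4 (solubility = 0.460 mM, k = 0.161 min⁻¹)
    substrate + catalyst intermediate A → catalyst intermediate B (k = 246 L mol⁻¹ min⁻¹)

The factor counts turns up to the trapping of the catalyst, so at 12 h we multiply the catalyst charge by its trapped share. Thursday's, with 90.6 % trapped, reckons at 26.6 % against 27.0 % found. The neighbour with 0.12 mol% of free catalyst, its other charges as in Thursday's, has 88.6 % trapped, so the same reckoning gives 7.01 %, and that flask stands at 7.12 % of product with 92.9 % of its substrate left.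

The numbers in the tables are calculated with constants of no real substance.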